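# Proposed synthesis of 7-methoxy-3-(5-methoxy-2,2-dimethyl-2H-chromen-6-yl)-4H-chromen-4-one (15)

**Numbering used throughout:** 1 2,4-dihydroxybenzaldehyde; 2 prenal; 3 chromene salicylaldehyde; 4 ethyl diazoacetate; 5 hemiacetal; 6 furochromene ester; 7 Weinreb amide; 8 2-bromo-5-methoxyphenol; 9 its MOM ether; 10 aryllithium; 11 MOM-protected aryl ketone; 12 free hydroxy ketone; 13 bicyclic acetal; 14 2'-hydroxyisoflavone; 15 target.

**Remark on locants:** isoflavone numbering is used for 12–15 (O1, C2, C3, C4 in ring C; primed atoms in ring B; ring D is the dimethylpyran with O1'' on C4', C2'' the CMe2 carbon and C4'' on C3'). The tricyclic benzofurans are numbered as 7H-furo[2,3-f]chromenes (furan O1, C2, C3; pyran O6, C7).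

## Analysis of the target

Compound 15 is an isoflavone: a benzene ring A fused to the γ-pyranone ring C, with aryl ring B on C3. Ring A carries only the 7-methoxy group. Ring B is substituted at four contiguous positions: C1' (bond to C3), C2' (OMe), and C3'/C4', across which the 2,2-dimethyl-2H-pyran ring D is fused with its oxygen on C4' and its C3''=C4'' alkene on C3'. There is no stereocentre, so every selectivity question is constitutional: the angular fusion of ring D, which of the three phenolic oxygens is methylated, and arylation at C3 rather than C2. The sensitive sites are the ring D alkene and pyranone C2. The alkene protonates to a benzylic cation flanked by two ortho oxygens and is also vulnerable to oxidants, halogens, soft metal electrophiles and hydrogenation. C2 is a Michael acceptor that hard nucleophiles can open. The difficulty lies in the C3–C1' bond, which is hindered by the C4 carbonyl and the 2'-substituent, and in the dense, differentiated oxygenation of ring B. The strategy rests on one feature: O2' is ortho to the C1'–C3 bond, so O2', C2', C1', C3 and C2 can be closed into a furan. A 2'-hydroxyisoflavone is therefore a constitutional isomer of a 3-(2-hydroxyaroyl)benzofuran. The two differ only in whether O1 of ring A or O2' of ring B is bonded to C2.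

## Retrosynthetic reasoning

**15 to 14.** The O2'–CH3 bond is cut last. O2' is the oxygen that must serve as the furan oxygen in the isomeric benzofuran, so it appears as a free phenol only after the ring switch. At that point it is the only free hydroxyl: O7 is methylated from the start and O4' is tied up in ring D. The forward reaction is a simple O-methylation.

**14 to 12 (and 11).** The O1–C2 bond of ring C is exchanged for an O2'–C2 bond, which leads to the isomeric benzofuranyl ketone 12. This removes the need to make the hindered C3–C1' bond on a chromone, since it becomes the C3–C3a bond of a benzofuran and is formed when that ring is built. It also means ring C does not have to be assembled from a deoxybenzoin and a one-carbon unit. The forward reaction must let the ring A phenol add to furan C2 and then break the furan C2–O bond. Because that phenol must stay masked until this point, 12 is carried as its MOM ether 11, and the deprotecting acid also drives the switch.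

**11 to 7 and 10.** The bond between the carbonyl carbon (future C4) and the ring A carbon (future C4a) is cut. The nucleophile is then a simple aryllithium 10 whose position is fixed by the bromine of 9, made from phenol 8. The electrophile is the N-methoxy-N-methyl amide 7, which stops at the ketone. The alternatives are worse: electrophilic acylation of a benzofuran prefers C2, and metalation at furan C3 invites ring opening. The MOM group tolerates the organolithium and supports it by chelation.

**7 to 6.** This is a functional group interchange from amide to ethyl ester, chosen because the ester is what the benzofuran synthesis delivers.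

**6 to 3 and 4.** The furan ring is taken apart into salicylaldehyde 3 and diazo ester 4. In the forward direction the aldehyde carbon of 3 becomes furan C2 (future C2), the diazo carbon becomes furan C3 (future C3) and the ester carbon becomes the future C4. The ring B carbon shifts from the aldehyde carbon to the diazo carbon, and this 1,2-aryl shift makes the future C3–C1' bond early, on a small molecule and without a metal. The phenol oxygen of 3 then closes the furan.

**3 to 1 and 2.** Ring D is cut at O1''–C2'' and at C4''–C3', which gives the resorcinol aldehyde 1 and enal 2. In 1 the ring carbon between the two hydroxyls is the most nucleophilic, and the hydroxyl ortho to the aldehyde is locked in a hydrogen bond. The other hydroxyl therefore closes the pyran, and the angular chromene 3 retains the salicylaldehyde unit that the next step needs.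

## Alternatives that were turned down

**Alternative 1:** Ring B is dismantled completely and rebuilt by a photochemical Danheiser benzannulation.
- **Key step:** Irradiation of diazoketone A1 triggers a Wolff rearrangement (forming C5'–C6'). A ketene–alkyne [2+2] cycloaddition with siloxyalkyne A2 follows (C2'–C3' and C4'–C5'), then four-electron ring opening and six-electron closure (C1'–C2'), to give phenol A3.
- **For:** Every ring B substituent is placed unambiguously, the C3–C1' bond never has to be formed because it is already the chromone–vinyl bond of A1, and the route is convergent.
- **Against:** The chromone of A1 absorbs in the same region and is photoreactive at C2=C3. A1 needs diazo chemistry on a base-sensitive chromone acrylic acid, and A2 is a non-commercial ynol silyl ether. After A3 three further operations remain: methylation at O2', desilylation, and oxidative closure of the prenyl group onto O4' with DDQ to form ring D. The estimated length is well over ten steps.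
- **Comparison:** It is stronger in regiochemical certainty for ring B, since nothing depends on the innate selectivity of a chromenylation. The chosen route offers instead seven thermal steps from four commercial compounds, with no photochemistry on a chromone.

**Alternative 2:** Ring C is cut at C3–C4.
- **Key step:** An N-heterocyclic carbene (triazolium salt with DBU) inverts the polarity of the aldehyde carbon of keto-aldehyde A4. This carbon adds to the tethered aryl ketone in a 6-exo-trig crossed benzoin to give the racemic tertiary alcohol A5. Dehydration across C2–C3 would then give 15.
- **For:** It is catalytic and metal-free, ring B arrives with the 2'-methoxy group and ring D already in place, and no organolithium or late methylation is needed.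
- **Against:** The ketone of A4 is electron-rich and twisted by the ortho methoxy group, so it is a poor acceptor. Assembly of A4 requires α-halogenation of a ring B acetyl group in competition with halogen addition to the ring D alkene. Dehydration of A5 must ionise or activate a tertiary carbinol next to a carbonyl under conditions that threaten ring D, with retro-benzoin cleavage as a base-side escape. A stereocentre is made only to be destroyed.
- **Comparison:** The step count is similar (about six to seven), and the alternative is stronger in operational mildness. The chosen route delivers the pyranone at the correct oxidation level directly from the switch.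

**Alternative 3:** The C3–C1' bond is made by an oxidative 1,2-aryl shift of a chalcone.
- **Key step:** Tl(NO3)3 (trivalent thallium) in methanol shifts ring B of chalcone A6 from the β- to the α-carbon, and acid work-up closes O1–C2 to give A7.
- **Constraint:** Ring D must be carried saturated, because the ring D alkene would be oxythallated first. A7 is therefore a chroman, and a final benzylic dehydrogenation with DDQ is needed to reach 15.
- **For:** It is the shortest sequence (aldol, rearrangement and cyclisation, dehydrogenation; about four to five steps), it is biomimetic, the electron-rich ring B migrates readily, and both methyl ethers are present from the start.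
- **Against:** It uses a stoichiometric, highly toxic thallium salt, aurone or flavone formation can compete with a free ortho-hydroxychalcone, and the closing DDQ dehydrogenation of A7 adds an oxidation at the end on the most valuable intermediate.
- **Comparison:** The alternative is clearly stronger in step economy. The chosen route avoids thallium, keeps ring D unsaturated from step 1, and places the aryl shift that creates C3–C1' at step 2.

Key step: step 6

## Route

Step 1
Reactants: 1 2,4-dihydroxybenzaldehyde; 2 prenal (3-methylbut-2-enal)
Product: 3 5-hydroxy-2,2-dimethyl-2H-chromene-6-carbaldehyde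
Conditions: pyridine, 120 °C
Reagents that add atoms: none
Why: Base-promoted chromenylation (formal [3+3] annulation): aldol-type C-alkylation at the ring carbon between the two hydroxyls, dehydration to an ortho-quinone methide dienone and oxa-6π electrocyclisation. The hydroxyl ortho to the aldehyde stays hydrogen-bonded, so the other hydroxyl closes the pyran and the angular isomer with an intact salicylaldehyde unit is expected.

Step 2
Reactants: 3 5-hydroxy-2,2-dimethyl-2H-chromene-6-carbaldehyde; 4 ethyl diazoacetate
Product: 6 ethyl 7,7-dimethyl-7H-furo[2,3-f]chromene-3-carboxylate, via hemiacetal 5 (not isolated)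
Conditions: HBF4·OEt2 (10 mol%), CH2Cl2, rt; then p-TsOH·H2O (cat.), toluene, 80 °C
Reagents that add atoms: none
Why: Acid-catalysed benzofuran-3-carboxylate synthesis from a salicylaldehyde and a diazo ester: addition of 4 to the activated aldehyde, 1,2-shift of the electron-rich aryl group with loss of N2, closure to hemiacetal 5 and dehydration to the furan. The two oxygen donors favour the aryl shift over the hydride shift of the Roskamp pathway, and this shift creates the future C3–C1' bond. TsOH in warm toluene, under which 2,2-dimethylchromenes are themselves made by dehydration, is used in place of concentrated mineral acid to spare ring D.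

Step 3
Reactants: 6 ethyl 7,7-dimethyl-7H-furo[2,3-f]chromene-3-carboxylate
Product: 7 N-methoxy-N,7,7-trimethyl-7H-furo[2,3-f]chromene-3-carboxamide
Conditions: MeNHOMe·HCl, i-PrMgCl, THF, −20 to 0 °C
Reagents that add atoms: N,O-dimethylhydroxylamine hydrochloride, CNOC.Cl
Why: Direct aminolysis of the ester by the chloromagnesium amide formed in the flask (Weinreb amide synthesis); the ring D alkene and the furan are inert to this reagent at low temperature.

Step 4
Reactants: 8 2-bromo-5-methoxyphenol
Product: 9 1-bromo-4-methoxy-2-(methoxymethoxy)benzene
Conditions: NaH, MOMCl, THF, 0 °C to rt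
Reagents that add atoms: chloromethyl methyl ether (MOMCl), COCCl
Why: Williamson-type O-alkylation of the sodium phenoxide; the MOM acetal withstands organolithium reagents, chelates the ortho lithium and is removed by the acid of step 6.

Step 5
Reactants: 9 1-bromo-4-methoxy-2-(methoxymethoxy)benzene; 7 N-methoxy-N,7,7-trimethyl-7H-furo[2,3-f]chromene-3-carboxamide
Product: 11 (7,7-dimethyl-7H-furo[2,3-f]chromen-3-yl)[4-methoxy-2-(methoxymethoxy)phenyl]methanone, via aryllithium 10 (not isolated)
Conditions: n-BuLi, THF, −78 °C; then 7, −78 to 0 °C; aq. NH4Cl
Reagents that add atoms: none
Why: Bromine–lithium exchange is fast at −78 °C and fixes the metal para to OMe and ortho to OMOM, a site that direct ortho-lithiation would not select. The Weinreb ketone synthesis then stops at the ketone because collapse of the adduct is deferred to the quench.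

Step 6
Reactants: 11 (7,7-dimethyl-7H-furo[2,3-f]chromen-3-yl)[4-methoxy-2-(methoxymethoxy)phenyl]methanone
Product: 14 3-(5-hydroxy-2,2-dimethyl-2H-chromen-6-yl)-7-methoxy-4H-chromen-4-one, via hydroxy ketone 12 (not isolated), via bicyclic acetal 13 (not isolated)
Conditions: 3 M aq. HCl, MeOH, 55 °C
Reagents that add atoms: none
Why: Aqueous-methanolic HCl first cleaves the MOM acetal and sets free the ring A phenol of 12, which sits ortho to the ketone. Protonation of the ketone, a vinylogous ester through the furan oxygen, makes furan C2 an oxocarbenium-like centre, and the phenol adds to it in a 6-endo-trig oxa-Michael step that forms O1–C2 and closes the pyranone ring C as bicyclic acetal enol 13. Protonation of 13 on the furan oxygen and β-elimination across C2–C3 then break the old O2'–C2 bond, open the furan and release the C2' phenol of 14. The closest known reaction type is the tandem deprotection and ring-opening/cyclisation of 3-(2-alkoxybenzoyl)benzofurans to 2'-hydroxyisoflavones, a case of the addition–elimination that nucleophiles undergo at C2 of 3-acylbenzofurans and chromones. No stereocentre is set: the acetal carbon of 13 is racemic and returns to sp2 in 14. The step needs one phenol to react and the equilibrium to lie on the product side. Only the ring A hydroxyl can reach C2, and acetal 13 ionises far more easily towards the 4-hydroxybenzopyrylium ion (the protonated chromone) than towards the benzofuranium ion, so acid drains the mixture to the γ-pyranone, whose new 2'-OH can hydrogen-bond to C4=O. The ring D alkene must survive, which the dilute acid and moderate temperature are chosen to secure.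

Step 7
Reactants: 14 3-(5-hydroxy-2,2-dimethyl-2H-chromen-6-yl)-7-methoxy-4H-chromen-4-one
Product: 15 7-methoxy-3-(5-methoxy-2,2-dimethyl-2H-chromen-6-yl)-4H-chromen-4-one
Conditions: MeI, K2CO3, acetone, reflux
Reagents that add atoms: iodomethane, CI
Why: Williamson O-methylation of the only free phenol; the 7-methoxy group and ring D offer no competing site, and the alkene is untouched by these conditions.

## Compound list

1 | 2,4-dihydroxybenzaldehyde | O=Cc1ccc(O)cc1O | starting material
2 | prenal (3-methylbut-2-enal) | CC(C)=CC=O | starting material
3 | 5-hydroxy-2,2-dimethyl-2H-chromene-6-carbaldehyde | O=Cc1ccc2OC(C)(C)C=Cc2c1O | intermediate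
4 | ethyl diazoacetate | CCOC(=O)C=[N+]=[N-] | starting material
5 | ethyl 2-hydroxy-7,7-dimethyl-2,3-dihydro-7H-furo[2,3-f]chromene-3-carboxylate (hemiacetal, racemic, mixture of C2 epimers, not isolated) | CCOC(=O)C1C(O)Oc2c1ccc1OC(C)(C)C=Cc21 | intermediate
6 | ethyl 7,7-dimethyl-7H-furo[2,3-f]chromene-3-carboxylate (benzofuran-3-carboxylate with the 2,2-dimethyl-2H-pyran fused across benzofuran C6–C7, pyran oxygen on C6) | CCOC(=O)c1coc2c1ccc1OC(C)(C)C=Cc21 | intermediate
7 | N-methoxy-N,7,7-trimethyl-7H-furo[2,3-f]chromene-3-carboxamide | CON(C)C(=O)c1coc2c1ccc1OC(C)(C)C=Cc21 | intermediate
8 | 2-bromo-5-methoxyphenol | COc1ccc(Br)c(O)c1 | starting material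
9 | 1-bromo-4-methoxy-2-(methoxymethoxy)benzene | COCOc1cc(OC)ccc1Br | intermediate
10 | [4-methoxy-2-(methoxymethoxy)phenyl]lithium (not isolated) | [Li]c1ccc(OC)cc1OCOC | intermediate
11 | (7,7-dimethyl-7H-furo[2,3-f]chromen-3-yl)[4-methoxy-2-(methoxymethoxy)phenyl]methanone | COCOc1cc(OC)ccc1C(=O)c1coc2c1ccc1OC(C)(C)C=Cc21 | intermediate
12 | (7,7-dimethyl-7H-furo[2,3-f]chromen-3-yl)(2-hydroxy-4-methoxyphenyl)methanone (not isolated) | COc1ccc(C(=O)c2coc3c2ccc2OC(C)(C)C=Cc23)c(O)c1 | intermediate
13 | bicyclic acetal enol: 7-methoxy-2H-chromen-4-ol whose C2 is bonded to the ring B oxygen O2' and whose C3 is bonded to ring B carbon C1' (C2/C3-fused dihydrobenzofuran, ring D intact; racemic at C2, not isolated) | COc1ccc2C(O)=C3c4ccc5OC(C)(C)C=Cc5c4OC3Oc2c1 | intermediate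
14 | 3-(5-hydroxy-2,2-dimethyl-2H-chromen-6-yl)-7-methoxy-4H-chromen-4-one | COc1ccc2c(=O)c(-c3ccc4OC(C)(C)C=Cc4c3O)coc2c1 | intermediate
15 | 7-methoxy-3-(5-methoxy-2,2-dimethyl-2H-chromen-6-yl)-4H-chromen-4-one | COc1ccc2c(=O)c(-c3ccc4c(c3OC)C=CC(C)(C)O4)coc2c1 | target

## Step count and least certain steps

Total step count: 7. Longest linear sequence: 6 steps (steps 1, 2, 3, 5, 6, 7 from 1); the ring A branch (step 4, 8 to 9) joins at step 5.

**Step 6 (key step).**
- Risk: the switch may stall at the hydroxy ketone stage, because the phenol is held in a strong hydrogen bond to the ketone and the furan must give up its aromaticity. The longer heating then needed invites acid-promoted addition of solvent across the ring D alkene through the doubly oxygen-stabilised benzylic cation.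
- Fallback: run the switch in the anionic manifold with a fluoride-labile protecting group; it sets out from 8 and 7 and comes back at 14. Phenol 8 is alkylated with Me3SiCH2CH2OCH2Cl and NaH to give 1-bromo-4-methoxy-2-{[2-(trimethylsilyl)ethoxy]methoxy}benzene F1. Bromine–lithium exchange (n-BuLi, THF, −78 °C) gives (4-methoxy-2-{[2-(trimethylsilyl)ethoxy]methoxy}phenyl)lithium F2, which is added to 7 to give (7,7-dimethyl-7H-furo[2,3-f]chromen-3-yl)(4-methoxy-2-{[2-(trimethylsilyl)ethoxy]methoxy}phenyl)methanone F3. Bu4NF in THF at 50–60 °C removes the acetal without acid and releases the phenoxide of 12 in an aprotic medium. There the switch should run as an oxa-Michael addition followed by E1cB loss of the ring B phenoxide, and buffered work-up with AcOH should give 14.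

**Step 2.**
- Risk: the strong acid may cause oligomerisation or hydration of the ring D alkene during the diazo ester addition or the dehydration. A hydride shift in place of the aryl shift would divert material to a β-keto ester, though the electron-rich aryl group makes this less likely.
- Fallback: invert the order of ring construction; it sets out from 1 and 4 and comes back at 6. With no acid-labile alkene present, 1 and 4 under HBF4·OEt2 followed by concentrated H2SO4 should give ethyl 6-hydroxybenzofuran-3-carboxylate F4. Annulation of F4 with 2 in pyridine at 120 °C is then expected at C7, the ring carbon between the two oxygens (as in the angular chromenylation of 7-hydroxycoumarins), to give 6.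

**Step 5.**
- Risk: the amide is a vinylogous carbamate and therefore a sluggish acceptor, so aryllithium 10 may instead deprotonate furan C2–H, which the adjacent amide acidifies. This would quench the nucleophile and return 7.
- Fallback: add to an aldehyde and oxidise; it sets out from 7 and comes back at 11. LiAlH4 (THF, −40 °C) reduces 7 to 7,7-dimethyl-7H-furo[2,3-f]chromene-3-carbaldehyde F5. Aryllithium 10 adds to this far more electrophilic carbonyl at −78 °C to give racemic (7,7-dimethyl-7H-furo[2,3-f]chromen-3-yl)[4-methoxy-2-(methoxymethoxy)phenyl]methanol F6. MnO2 in CH2Cl2 oxidises the doubly activated carbinol to 11.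

**Step 7.**
- Risk: under carbonate the 2'-phenoxide can re-add to C2 and reverse the ring switch. Methylation of the ring A phenoxide formed in this way would fix the benzofuran skeleton irreversibly.
- Fallback: methylate without a free phenoxide; it sets out from 14 and comes back at 15. Me3SiCHN2 in MeOH–toluene at rt methylates by proton transfer to the diazoalkane and immediate collapse of the ion pair, so no phenoxide accumulates. This fallback makes no new compound (F0).

## Further compounds

F1 | step 6 | 1-bromo-4-methoxy-2-{[2-(trimethylsilyl)ethoxy]methoxy}benzene | COc1ccc(Br)c(OCOCC[Si](C)(C)C)c1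
F2 | step 6 | (4-methoxy-2-{[2-(trimethylsilyl)ethoxy]methoxy}phenyl)lithium | [Li]c1ccc(OC)cc1OCOCC[Si](C)(C)C
F3 | step 6 | (7,7-dimethyl-7H-furo[2,3-f]chromen-3-yl)(4-methoxy-2-{[2-(trimethylsilyl)ethoxy]methoxy}phenyl)methanone | COc1ccc(C(=O)c2coc3c2ccc2OC(C)(C)C=Cc23)c(OCOCC[Si](C)(C)C)c1
F4 | step 2 | ethyl 6-hydroxybenzofuran-3-carboxylate | CCOC(=O)c1coc2cc(O)ccc12
F5 | step 5 | 7,7-dimethyl-7H-furo[2,3-f]chromene-3-carbaldehyde | O=Cc1coc2c1ccc1OC(C)(C)C=Cc21
F6 | step 5 | (7,7-dimethyl-7H-furo[2,3-f]chromen-3-yl)[4-methoxy-2-(methoxymethoxy)phenyl]methanol (racemic) | COCOc1cc(OC)ccc1C(O)c1coc2c1ccc1OC(C)(C)C=Cc21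
F0 | step 7 | none | none
A1 | alternative 1 | (E)-1-diazo-4-(7-methoxy-4-oxo-4H-chromen-3-yl)but-3-en-2-one | COc1ccc2c(=O)c(/C=C/C(=O)C=[N+]=[N-])coc2c1
A2 | alternative 1 | triisopropyl[(5-methylhex-4-en-1-yn-1-yl)oxy]silane | CC(C)=CCC#CO[Si](C(C)C)(C(C)C)C(C)C
A3 | alternative 1 | 3-[2-hydroxy-3-(3-methylbut-2-en-1-yl)-4-(triisopropylsilyloxy)phenyl]-7-methoxy-4H-chromen-4-one | COc1ccc2c(=O)c(-c3ccc(O[Si](C(C)C)(C(C)C)C(C)C)c(CC=C(C)C)c3O)coc2c1
A4 | alternative 2 | 4-methoxy-2-[2-(5-methoxy-2,2-dimethyl-2H-chromen-6-yl)-2-oxoethoxy]benzaldehyde | COc1ccc(C=O)c(OCC(=O)c2ccc3OC(C)(C)C=Cc3c2OC)c1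
A5 | alternative 2 | 3-hydroxy-7-methoxy-3-(5-methoxy-2,2-dimethyl-2H-chromen-6-yl)chroman-4-one (racemic) | COc1ccc2c(c1)OCC(O)(c1ccc3OC(C)(C)C=Cc3c1OC)C2=O
A6 | alternative 3 | (E)-1-(2-hydroxy-4-methoxyphenyl)-3-(5-methoxy-2,2-dimethylchroman-6-yl)prop-2-en-1-one | COc1ccc(C(=O)/C=C/c2ccc3OC(C)(C)CCc3c2OC)c(O)c1
A7 | alternative 3 | 7-methoxy-3-(5-methoxy-2,2-dimethylchroman-6-yl)-4H-chromen-4-one | COc1ccc2c(=O)c(-c3ccc4OC(C)(C)CCc4c3OC)coc2c1
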